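**Retrosynthetic overview**
- The target is opened at the carbinol: both stereocentres come from one asymmetric transfer hydrogenation with dynamic kinetic resolution of the racemic α-aryloxy ketone.
- The ketone is cut at C7–C8. The aroyl carbon (from 3,4,5-trimethoxybenzoyl chloride) is joined to the oxygen-bearing C8 used as a nucleophile: an α-aryloxyethyl d1 synthon released by decarboxylation of a 2-aryloxypropanoic acid under nickel/photoredox catalysis.
- The acid comes from methoxyeugenol and 2-bromopropanoic acid by Williamson etherification.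
- No ring is formed; both benzene rings are bought intact.

Assumption: the SMILES is read as the threo isomer, (1S,2S)-2-(4-allyl-2,6-dimethoxyphenoxy)-1-(3,4,5-trimethoxyphenyl)propan-1-ol (C7 = C1 carbinol, C8 = C2 ether carbon), and 4-allyl-2,6-dimethoxyphenol is taken as a commercial flavour chemical.

Abbreviations: dF(CF3)ppy = 2-(2,4-difluorophenyl)-5-(trifluoromethyl)pyridine; dtbbpy = 4,4'-di-tert-butyl-2,2'-bipyridine; TsDPEN = N-tosyl-1,2-diphenylethylenediamine; glyme/DME = 1,2-dimethoxyethane.

**Route**

Step 1
Reactants: 1 4-allyl-2,6-dimethoxyphenol (methoxyeugenol); 2 racemic 2-bromopropanoic acid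
Product: 3 racemic 2-(4-allyl-2,6-dimethoxyphenoxy)propanoic acid
Conditions: NaH (2.5 equiv), THF, 0 °C to reflux; then aq. HCl
Reagents that add atoms: none
Why: Williamson ether synthesis (SN2) in which the sodium phenoxide of 1 displaces bromide from sodium 2-bromopropanoate, giving the free acid without an ester hydrolysis step; the new centre is left racemic because it is erased in step 2.

Step 2
Reactants: 3 racemic 2-(4-allyl-2,6-dimethoxyphenoxy)propanoic acid; 4 3,4,5-trimethoxybenzoyl chloride
Product: 6 racemic 2-(4-allyl-2,6-dimethoxyphenoxy)-1-(3,4,5-trimethoxyphenyl)propan-1-one, via mixed anhydride 5 (not isolated)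
Conditions: DBU (1.2 equiv), DME, rt, 15 min; then Ir[dF(CF3)ppy]2(dtbbpy)PF6 (1 mol%), NiCl2·glyme (5 mol%), dtbbpy (5 mol%), blue LEDs, rt, degassed
Reagents that add atoms: none
Why: Metallaphotoredox decarboxylative acylation (CO2 extrusion–recombination), in which zerovalent nickel inserts into the aroyl C–O bond of 5, the photo-oxidised carboxylate loses CO2 to give the α-aryloxyethyl radical (a reversed-polarity α-oxy carbanion equivalent at C8), and this is captured at nickel and reductively eliminated with the acyl carbon C7, so two natively electrophilic carbons are joined; C8 forms racemic through the planar radical, which is intended.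

Step 3
Reactants: 6 racemic 2-(4-allyl-2,6-dimethoxyphenoxy)-1-(3,4,5-trimethoxyphenyl)propan-1-one
Product: 8 (1S,2S)-2-(4-allyl-2,6-dimethoxyphenoxy)-1-(3,4,5-trimethoxyphenyl)propan-1-ol, via enol 7 (not isolated)
Conditions: RuCl[(R,R)-TsDPEN](p-cymene) (2 mol%), HCO2H/Et3N (1:2), DMF, 40 °C
Reagents that add atoms: none
Why: Noyori–Ikariya asymmetric transfer hydrogenation with dynamic kinetic resolution, in which Et3N racemises the acidic C8–H of 6 through enol 7 while the (R,R)-catalyst delivers hydride to the face that gives the (1S) carbinol (the sense that gives (S,S)-hydrobenzoin from benzoin), a face that is the Felkin–Anh face only for (S)-6, so the matched enantiomer is drained to the threo (1S,2S) product and the isolated allyl alkene is untouched by this outer-sphere hydride transfer.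

**Compound list**

1 | 4-allyl-2,6-dimethoxyphenol (methoxyeugenol) | C=CCc1cc(OC)c(O)c(OC)c1 | starting material
2 | 2-bromopropanoic acid (racemic) | CC(Br)C(=O)O | starting material
3 | 2-(4-allyl-2,6-dimethoxyphenoxy)propanoic acid (racemic) | C=CCc1cc(OC)c(OC(C)C(=O)O)c(OC)c1 | intermediate
4 | 3,4,5-trimethoxybenzoyl chloride | COc1cc(C(=O)Cl)cc(OC)c1OC | starting material
5 | 2-(4-allyl-2,6-dimethoxyphenoxy)propanoic 3,4,5-trimethoxybenzoic anhydride (racemic, not isolated) | C=CCc1cc(OC)c(OC(C)C(=O)OC(=O)c2cc(OC)c(OC)c(OC)c2)c(OC)c1 | intermediate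
6 | 2-(4-allyl-2,6-dimethoxyphenoxy)-1-(3,4,5-trimethoxyphenyl)propan-1-one (racemic) | C=CCc1cc(OC)c(OC(C)C(=O)c2cc(OC)c(OC)c(OC)c2)c(OC)c1 | intermediate
7 | 2-(4-allyl-2,6-dimethoxyphenoxy)-1-(3,4,5-trimethoxyphenyl)prop-1-en-1-ol (enol of 6, drawn Z; either geometry serves; not isolated) | C=CCc1cc(OC)c(O/C(C)=C(\O)c2cc(OC)c(OC)c(OC)c2)c(OC)c1 | intermediate
8 | (1S,2S)-2-(4-allyl-2,6-dimethoxyphenoxy)-1-(3,4,5-trimethoxyphenyl)propan-1-ol | C=CCc1cc(OC)c(O[C@@H](C)[C@@H](O)c2cc(OC)c(OC)c(OC)c2)c(OC)c1 | target

**Totals**

Total step count: 3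
Longest linear sequence: 3 steps (1 → 3 → 6 → 8)

**Steps most likely to fail**

1. Step 2 (key coupling). The product is an α-aryloxy aryl ketone, a motif that can suffer photoreductive C–O cleavage. The secondary alkyl–nickel species can also β-hydride eliminate, giving an aryl vinyl ether and a nickel hydride that may move the allyl double bond into conjugation. The allylic–benzylic CH2 is a third site for unwanted hydrogen abstraction.
Fallback, setting out from 3 and returning at 6: 3 is esterified with N-hydroxyphthalimide (N,N'-diisopropylcarbodiimide, cat. DMAP, CH2Cl2, rt) to the redox-active ester 1,3-dioxoisoindolin-2-yl 2-(4-allyl-2,6-dimethoxyphenoxy)propanoate F2. F2 is then heated with 3,4,5-trimethoxybenzaldehyde under N-heterocyclic carbene catalysis (N-aryl thiazolium precatalyst 10 mol%, Cs2CO3 20 mol%, DMSO, 60 °C). The Breslow intermediate, a true acyl anion equivalent, transfers one electron to F2, which loses phthalimide anion and CO2. The ketyl and α-aryloxyethyl radicals then recombine to give ketone 6 without light or nickel.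

2. Step 3 (dynamic kinetic resolution). The C8–H of 6 is not benzylic, so racemisation may lag behind reduction and erode dr and ee. The threo preference rests on the Felkin–Anh match and on the benzoin analogy rather than on this exact substrate.
Fallback, setting out from 6 and returning at 8: 6 is reduced under non-chelating conditions (NaBH4, 15-crown-5, i-PrOH, 0 °C), where Felkin–Anh control favours the racemic threo alcohol, rac-threo-2-(4-allyl-2,6-dimethoxyphenoxy)-1-(3,4,5-trimethoxyphenyl)propan-1-ol F3. The minor erythro isomer is removed on silica. F3 is resolved by preparative chiral supercritical-fluid chromatography on an amylose carbamate phase to give 8. The yield is capped at 50%, but the unwanted enantiomer can be oxidised back to 6 and recycled.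

3. Step 1 (etherification with the free bromo acid). The hindered 2,6-dimethoxyphenoxide may react slowly with a secondary α-bromo carboxylate, and E2 loss of HBr to acrylate competes.
Fallback, setting out from 1 and returning at 3: Mitsunobu etherification of 1 with racemic ethyl lactate (PPh3, diisopropyl azodicarboxylate, THF, 0 °C to rt) gives ethyl 2-(4-allyl-2,6-dimethoxyphenoxy)propanoate F1. Saponification of F1 (LiOH, THF/H2O, rt; then aq. HCl) gives acid 3.

**Further compounds**

F1 | step 1 | ethyl 2-(4-allyl-2,6-dimethoxyphenoxy)propanoate (racemic) | C=CCc1cc(OC)c(OC(C)C(=O)OCC)c(OC)c1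
F2 | step 2 | 1,3-dioxoisoindolin-2-yl 2-(4-allyl-2,6-dimethoxyphenoxy)propanoate (racemic) | C=CCc1cc(OC)c(OC(C)C(=O)ON2C(=O)c3ccccc3C2=O)c(OC)c1
F3 | step 3 | rac-threo-2-(4-allyl-2,6-dimethoxyphenoxy)-1-(3,4,5-trimethoxyphenyl)propan-1-ol (1:1 mixture of the (1S,2S) and (1R,2R) enantiomers) | C=CCc1cc(OC)c(O[C@@H](C)[C@@H](O)c2cc(OC)c(OC)c(OC)c2)c(OC)c1.C=CCc1cc(OC)c(O[C@H](C)[C@H](O)c2cc(OC)c(OC)c(OC)c2)c(OC)c1
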